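## Retrosynthetic overview

- **Numbering:** chroman-2-one numbers are used, plain for the 5,7-dihydroxy unit A (benzo ring A) and primed for the 5,6,7,8-tetrahydroxy unit B (benzo ring B). The SMILES string reads as 3R,4R,3'S,4'R, which is trans in unit A and cis in unit B.
- **Feature used:** C4 bears a 4-hydroxyphenyl group, so a C4H2 group para to that phenol lies two electrons and two protons below a para-quinone methide whose electrophilic end is C4. Ring A is a 1,3,5-trioxygenated benzene whose two carbons ortho to O1 are equivalent, so either one becomes C4a.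
- **Disconnections, backwards:** seven O-methyl ethers; C3'-H and C4'-H (syn hydrogenation of a coumarin B); C4-C4a (anodic quinone methide formation with Friedel-Crafts closure of lactone ring A); the O1-C2 aryl ester; C3-C4 (auxiliary-controlled benzylation that sets C3).
- **Timing of C3:** C3 is set only after the strongly basic condensation that builds coumarin B. Its hydrogen is alpha to a carbonyl group and allylic to C3'=C4', so it could not be trusted to survive that step or a saponification.
- **Ring order:** the pyranone ring of unit B is formed first (step 4) and lactone ring A second (step 10). All benzene rings are bought.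

Key step: step 10

Assumption: 4-(benzyloxy)benzyl bromide, methyl 4-chloro-4-oxobutanoate and both enantiomers of 4-benzyl-2-oxazolidinone are taken as commercial. The phenol freed for the key step is carried unprotected to the end, since neither hydrogenation nor BBr3 needs it capped.

Abbreviation: CouB = 5,6,7,8-tetramethoxy-4-(4-methoxyphenyl)-2-oxo-2H-chromen-3-yl (coumarin B joined through C3').

## Route

Step 1
Reactants: 1 1,2,3,4-tetramethoxybenzene
Product: 4 2,3,4,5-tetramethoxyphenol, via aryllithium 2 (not isolated), via dimethyl arylboronate 3 (not isolated)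
Conditions: n-BuLi, TMEDA, THF, 0 °C; B(OMe)3, −78 °C to rt; 30% aq. H2O2, 0 °C to rt
Reagents that add atoms: hydrogen peroxide, OO; n-butyllithium, [Li]CCCC (lithium, only in 2); trimethyl borate, COB(OC)OC (boron and two methoxy groups, only in 3)
Why: Directed ortho-lithiation next to a methoxy group (both ring hydrogens are equivalent), borylation and boronate oxidation with 1,2-aryl shift form a standard arene-to-phenol sequence, and no stereocentre is formed.

Step 2
Reactants: 4 2,3,4,5-tetramethoxyphenol; 5 4-methoxybenzoic acid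
Product: 6 (2-hydroxy-3,4,5,6-tetramethoxyphenyl)(4-methoxyphenyl)methanone
Conditions: BF3·OEt2 (neat), 85 °C; aq. NaOAc
Reagents that add atoms: 4-methoxybenzoic acid (5), COc1ccc(C(=O)O)cc1
Why: BF3-promoted Friedel-Crafts acylation of an electron-rich phenol (Fries-type ortho acylation) can only strike the single free ring carbon, which lies ortho to the hydroxy group, and BF3 is too mild to cleave the neighbouring methyl ethers.

Step 3
Reactants: 6 (2-hydroxy-3,4,5,6-tetramethoxyphenyl)(4-methoxyphenyl)methanone; 7 methyl 4-chloro-4-oxobutanoate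
Product: 8 2-(4-methoxybenzoyl)-3,4,5,6-tetramethoxyphenyl methyl succinate
Conditions: Et3N, DMAP (10 mol%), CH2Cl2, 0 °C to rt
Reagents that add atoms: methyl 4-chloro-4-oxobutanoate (7), COC(=O)CCC(=O)Cl
Why: DMAP-catalysed O-acylation of a phenol with an acid chloride overcomes the hydrogen bond and the two ortho groups of 6 and places the succinate CH2 that becomes C3' at six-ring distance from the ketone carbon.

Step 4
Reactants: 8 2-(4-methoxybenzoyl)-3,4,5,6-tetramethoxyphenyl methyl succinate
Product: 10 CouB-acetic acid, via bis-lactone 9 (not isolated)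
Conditions: KOt-Bu (2.2 equiv), THF, 0 °C to rt; dilute aq. HCl
Reagents that add atoms: none
Why: This is an intramolecular Stobbe condensation, in which the enolate next to the aryl ester adds to the diaryl ketone, the tertiary alkoxide lactonises onto the methyl ester to give 9, and E1cB opening of that five-membered lactone gives C3'=C4' and a carboxylate that drives the sequence, with no stereocentre left in 10.

Step 5
Reactants: 10 CouB-acetic acid; 11 (R)-4-benzyl-2-oxazolidinone
Product: 13 (R)-4-benzyl-3-(CouB-acetyl)oxazolidin-2-one, via mixed pivalic anhydride 12 (not isolated)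
Conditions: PivCl, Et3N, THF, −20 °C; then LiCl, 11, −20 °C to rt
Reagents that add atoms: (R)-4-benzyl-2-oxazolidinone (11), O=C1N[C@H](Cc2ccccc2)CO1; pivaloyl chloride, CC(C)(C)C(=O)Cl (pivaloyl group, only in 12)
Why: N-acylation of an oxazolidinone by a mixed anhydride under LiCl/Et3N activation needs no strong base, attack goes to the less hindered carbonyl group of 12, and the only stereocentre comes with the auxiliary.

Step 6
Reactants: 13 (R)-4-benzyl-3-(CouB-acetyl)oxazolidin-2-one; 14 4-(benzyloxy)benzyl bromide
Product: 16 (R)-4-benzyl-3-[(2R)-3-(4-benzyloxyphenyl)-2-CouB-propanoyl]oxazolidin-2-one, via sodium (Z)-enolate 15 (not isolated)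
Conditions: NaHMDS, THF, −78 °C; 14, −78 to −20 °C
Reagents that add atoms: 4-(benzyloxy)benzyl bromide (14), BrCc1ccc(OCc2ccccc2)cc1; sodium hexamethyldisilazide, C[Si](C)(C)[N-][Si](C)(C)C.[Na+] (sodium, only in 15)
Why: In this Evans asymmetric alkylation the chelated (Z)-enolate 15 is shielded on one face by the benzyl group of the (R)-auxiliary, so the reactive benzylic bromide enters from the other face, forms C3-C4 and sets C3 as R, while the gamma position C4' is fully substituted and does not compete.

Step 7
Reactants: 16 (R)-4-benzyl-3-[(2R)-3-(4-benzyloxyphenyl)-2-CouB-propanoyl]oxazolidin-2-one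
Product: 18 (2R)-3-(4-benzyloxyphenyl)-2-CouB-propanoic acid, via peroxy acid 17 (not isolated)
Conditions: LiOH, 30% aq. H2O2, THF-H2O, 0 °C; aq. Na2SO3; dilute aq. HCl
Reagents that add atoms: hydrogen peroxide, OO
Why: In the hydroperoxide cleavage of an N-acyloxazolidinone the weakly basic HOO− attacks the exocyclic carbonyl group at 0 °C without touching C3-H, sulfite reduces 17 to the acid, and any coumarin lactone that opens closes again on acidification because its alkene geometry is fixed.

Step 8
Reactants: 18 (2R)-3-(4-benzyloxyphenyl)-2-CouB-propanoic acid; 19 3,5-dimethoxyphenol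
Product: 20 3,5-dimethoxyphenyl (2R)-3-(4-benzyloxyphenyl)-2-CouB-propanoate
Conditions: N,N'-diisopropylcarbodiimide, DMAP (5 mol%), CH2Cl2, −20 to 0 °C
Reagents that add atoms: 3,5-dimethoxyphenol (19), COc1cc(O)cc(OC)c1
Why: This is a Steglich esterification with an unhindered phenol, run cold and with little DMAP because C3-H of the activated acid is prone to enolisation or ketene formation.

Step 9
Reactants: 20 3,5-dimethoxyphenyl (2R)-3-(4-benzyloxyphenyl)-2-CouB-propanoate
Product: 21 3,5-dimethoxyphenyl (2R)-3-(4-hydroxyphenyl)-2-CouB-propanoate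
Conditions: H2 (1 atm), Pd/C, EtOAc, rt
Reagents that add atoms: none
Why: Hydrogenolysis of a benzyl aryl ether is neutral, so C3 and the activated aryl ester are safe, and the tetrasubstituted C3'=C4' bond is not reduced at one atmosphere.

Step 10
Reactants: 21 3,5-dimethoxyphenyl (2R)-3-(4-hydroxyphenyl)-2-CouB-propanoate
Product: 23 (3R,4R)-4-(4-hydroxyphenyl)-5,7-dimethoxy-3-CouB-chroman-2-one (trans lactone A), via para-quinone methide 22 (not isolated)
Conditions: undivided parallel-plate flow cell (boron-doped diamond anode, platinum cathode, 0.25 mm gap); 21 (5 mmol/L), Bu4NPF6 (0.05 mol/L), CF3CO2H (20 mmol/L), HFIP-CH2Cl2 9:1, 10 °C; 2-3 mA/cm2, one pass, 2.0 F/mol at most; current set so that the anode stays below the oxidation onset of 20 (phenol-free control, cyclic voltammetry)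
Reagents that add atoms: none
Why: Proposed new method: at the anode the only free phenol of 21 should give up two electrons and two protons (O-H and one C4-H) to form para-quinone methide 22, which the acidic, non-nucleophilic medium activates by O-protonation or hydrogen bonding, after which the ring A carbon ortho to the ester oxygen adds to C4 (1,6-addition, an intramolecular Friedel-Crafts alkylation), proton loss restores both aromatic rings, and the protons are reduced to H2 at the cathode. The closest known reaction types are the anodic oxidation of 4-alkylphenols to para-quinone methides that are caught by an added nucleophile and the acid-catalysed 1,6-arylation of preformed para-quinone methides, whereas joining the two in one operation on a phenol without ortho blocking groups and through an ester tether has not been shown. Lactone ring A closes in the 6-exo-trig mode, since C4 enters the new six-membered ring and its double-bond partner in the cyclohexadienone stays outside. C4 is controlled by C3, because in the half-chair closing array the cyclohexadienone ring turns to the side of C3-H and away from CouB, which should lead to the trans (3R,4R) lactone. The step needs chemoselective oxidation of the phenol and site-selective arylation: ring B is deactivated by its acyloxy oxygen, by the conjugated lactone and by hydrogen bonding of HFIP to its twisted methoxy groups, the two ortho carbons of ring A are equivalent and lie ortho and para to methoxy groups, the third free carbon of ring A cannot reach C4, and the only other arene carbon within six-ring reach (an ortho carbon of the C4' anisyl ring) is meta to its methoxy group. CF3CO2H keeps proton reduction as the cathode reaction so that no alkoxide base meets 22 and removes its C3-H (which would give the cinnamate and erase C3), and one pass at no more than 2.0 F/mol with recovery of unreacted 21 limits further oxidation of the product phenol.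

Step 11
Reactants: 23 (3R,4R)-4-(4-hydroxyphenyl)-5,7-dimethoxy-3-CouB-chroman-2-one
Product: 24 (3R,4R)-4-(4-hydroxyphenyl)-5,7-dimethoxy-3-[(3S,4R)-5,6,7,8-tetramethoxy-4-(4-methoxyphenyl)-2-oxochroman-3-yl]chroman-2-one
Conditions: H2 (60 bar), Pd(OH)2/C, EtOAc-AcOH 4:1, 50 °C
Reagents that add atoms: none
Why: Heterogeneous catalytic hydrogenation of a coumarin C3=C4 bond adds both hydrogens to one face (cis C3'-H/C4'-H), and allylic 1,3-strain should hold C3-H in the plane of coumarin B beside the C4' aryl group, so the C4 diarylmethine blocks one face and hydrogen arrives from the face that carries only the C2 carbonyl group, which gives 3'S,4'R.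

Step 12
Reactants: 24 (3R,4R)-4-(4-hydroxyphenyl)-5,7-dimethoxy-3-[(3S,4R)-5,6,7,8-tetramethoxy-4-(4-methoxyphenyl)-2-oxochroman-3-yl]chroman-2-one
Product: 25 CNP0064734.4, (3R,4R,3'S,4'R)-5,7,5',6',7',8'-hexahydroxy-4,4'-bis(4-hydroxyphenyl)-3,3'-bichroman-2,2'-dione
Conditions: BBr3 (14 equiv), CH2Cl2, −78 to 0 °C; degassed ice-water, argon; reversed-phase chromatography with acidified, degassed eluent
Reagents that add atoms: none
Why: Cleavage of aryl methyl ethers with BBr3 (boron aryloxides hydrolysed on work-up) leaves the C-C bonds and the four stereocentres alone at or below 0 °C, a lactone that opens on quenching closes again in the acidic phase (either ortho oxygen of ring A or of ring B gives the same lactone), and exclusion of air guards the pentaoxygenated ring B.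

## Compound list

1 | 1,2,3,4-tetramethoxybenzene | COc1ccc(OC)c(OC)c1OC | starting material
2 | (2,3,4,5-tetramethoxyphenyl)lithium | [Li]c1cc(OC)c(OC)c(OC)c1OC | intermediate
3 | dimethyl (2,3,4,5-tetramethoxyphenyl)boronate | COB(OC)c1cc(OC)c(OC)c(OC)c1OC | intermediate
4 | 2,3,4,5-tetramethoxyphenol | Oc1cc(OC)c(OC)c(OC)c1OC | intermediate
5 | 4-methoxybenzoic acid | COc1ccc(C(=O)O)cc1 | starting material
6 | (2-hydroxy-3,4,5,6-tetramethoxyphenyl)(4-methoxyphenyl)methanone | COc1ccc(cc1)C(=O)c1c(O)c(OC)c(OC)c(OC)c1OC | intermediate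
7 | methyl 4-chloro-4-oxobutanoate | COC(=O)CCC(=O)Cl | starting material
8 | 2-(4-methoxybenzoyl)-3,4,5,6-tetramethoxyphenyl methyl succinate | COC(=O)CCC(=O)Oc1c(OC)c(OC)c(OC)c(OC)c1C(=O)c1ccc(OC)cc1 | intermediate
9 | cis-fused 6,7,8,9-tetramethoxy-9b-(4-methoxyphenyl)-3a,9b-dihydrofuro[3,2-c]chromene-2,4(3H)-dione (racemic, one enantiomer drawn) | O=C1C[C@@H]2C(=O)Oc3c(OC)c(OC)c(OC)c(OC)c3[C@]2(c2ccc(OC)cc2)O1 | intermediate
10 | 2-[5,6,7,8-tetramethoxy-4-(4-methoxyphenyl)-2-oxo-2H-chromen-3-yl]acetic acid (CouB-acetic acid) | OC(=O)CC1=C(c2ccc(OC)cc2)c2c(OC)c(OC)c(OC)c(OC)c2OC1=O | intermediate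
11 | (R)-4-benzyl-2-oxazolidinone | O=C1N[C@H](Cc2ccccc2)CO1 | starting material
12 | CouB-acetic pivalic anhydride | CC(C)(C)C(=O)OC(=O)CC1=C(c2ccc(OC)cc2)c2c(OC)c(OC)c(OC)c(OC)c2OC1=O | intermediate
13 | (R)-4-benzyl-3-(CouB-acetyl)oxazolidin-2-one | O=C(CC1=C(c2ccc(OC)cc2)c2c(OC)c(OC)c(OC)c(OC)c2OC1=O)N1[C@H](Cc2ccccc2)COC1=O | intermediate
14 | 4-(benzyloxy)benzyl bromide | BrCc1ccc(OCc2ccccc2)cc1 | starting material
15 | sodium (Z)-enolate of 13 | O=C1Oc2c(OC)c(OC)c(OC)c(OC)c2C(c2ccc(OC)cc2)=C1/C=C(\[O-])N1[C@H](Cc2ccccc2)COC1=O.[Na+] | intermediate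
16 | (R)-4-benzyl-3-[(2R)-3-(4-benzyloxyphenyl)-2-CouB-propanoyl]oxazolidin-2-one | O=C([C@H](Cc1ccc(OCc2ccccc2)cc1)C1=C(c2ccc(OC)cc2)c2c(OC)c(OC)c(OC)c(OC)c2OC1=O)N1[C@H](Cc2ccccc2)COC1=O | intermediate
17 | (2R)-3-(4-benzyloxyphenyl)-2-CouB-propaneperoxoic acid | OOC(=O)[C@H](Cc1ccc(OCc2ccccc2)cc1)C1=C(c2ccc(OC)cc2)c2c(OC)c(OC)c(OC)c(OC)c2OC1=O | intermediate
18 | (2R)-3-(4-benzyloxyphenyl)-2-CouB-propanoic acid | OC(=O)[C@H](Cc1ccc(OCc2ccccc2)cc1)C1=C(c2ccc(OC)cc2)c2c(OC)c(OC)c(OC)c(OC)c2OC1=O | intermediate
19 | 3,5-dimethoxyphenol | COc1cc(O)cc(OC)c1 | starting material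
20 | 3,5-dimethoxyphenyl (2R)-3-(4-benzyloxyphenyl)-2-CouB-propanoate | COc1cc(OC)cc(OC(=O)[C@H](Cc2ccc(OCc3ccccc3)cc2)C2=C(c3ccc(OC)cc3)c3c(OC)c(OC)c(OC)c(OC)c3OC2=O)c1 | intermediate
21 | 3,5-dimethoxyphenyl (2R)-3-(4-hydroxyphenyl)-2-CouB-propanoate (key-step precursor) | COc1cc(OC)cc(OC(=O)[C@H](Cc2ccc(O)cc2)C2=C(c3ccc(OC)cc3)c3c(OC)c(OC)c(OC)c(OC)c3OC2=O)c1 | intermediate
22 | 3,5-dimethoxyphenyl (2R)-2-CouB-3-(4-oxocyclohexa-2,5-dien-1-ylidene)propanoate (para-quinone methide) | COc1cc(OC)cc(OC(=O)[C@H](C=C2C=CC(=O)C=C2)C2=C(c3ccc(OC)cc3)c3c(OC)c(OC)c(OC)c(OC)c3OC2=O)c1 | intermediate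
23 | (3R,4R)-4-(4-hydroxyphenyl)-5,7-dimethoxy-3-CouB-chroman-2-one (key-step product) | O=C1Oc2cc(OC)cc(OC)c2[C@@H](c2ccc(O)cc2)[C@@H]1C1=C(c2ccc(OC)cc2)c2c(OC)c(OC)c(OC)c(OC)c2OC1=O | intermediate
24 | (3R,4R)-4-(4-hydroxyphenyl)-5,7-dimethoxy-3-[(3S,4R)-5,6,7,8-tetramethoxy-4-(4-methoxyphenyl)-2-oxochroman-3-yl]chroman-2-one | O=C1Oc2cc(OC)cc(OC)c2[C@@H](c2ccc(O)cc2)[C@@H]1[C@H]1C(=O)Oc2c(OC)c(OC)c(OC)c(OC)c2[C@H]1c1ccc(OC)cc1 | intermediate
25 | CNP0064734.4 | O=C1Oc2cc(O)cc(O)c2[C@@H](c2ccc(O)cc2)[C@@H]1[C@H]1C(=O)Oc2c(O)c(O)c(O)c(O)c2[C@H]1c1ccc(O)cc1 | target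

## Step count and risks

Total step count: 12. Longest linear sequence: 12 steps (1 to 25); all other building blocks are bought.

### 1. Step 10

**What may go wrong**
- The quinone methide or its cation loses the C3 hydrogen and tautomerises to the 4-hydroxycinnamate, which removes the stereocentre.
- Phenoxyl radicals couple with each other at their free ortho carbons before the second electron is taken.
- Ring B loses an electron in competition with the phenol.
- Closure is slow because the aryl ester must first turn into its less favoured s-cis rotamer.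
- The product phenol is oxidised further at its doubly benzylic C4-H.

**Fallback (sets out from 10, comes back at 23)**

The oxidation level of C4 is brought in by an aldol reaction instead of by C-H oxidation. Acid 10 is joined to (S)-4-benzyl-2-oxazolidinone as in step 5 to give the enantiomeric-auxiliary imide F1. Its dibutylboron (Z)-enolate (Bu2BOTf, i-Pr2NEt, CH2Cl2, −78 to 0 °C) adds to 4-(benzyloxy)benzaldehyde in an Evans syn aldol reaction. This reaction uses the enolate face opposite to that of an alkylation with the same auxiliary, so it creates the spatial arrangement at C3 that the route needs, in the syn aldol adduct F2.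

LiOH/H2O2 then gives the beta-hydroxy acid F3. N,N'-diisopropylcarbodiimide, a little DMAP and 19 give the beta-hydroxy aryl ester F4. Catalytic Bi(OTf)3 in CH2Cl2-HFIP ionises the benzylic alcohol to the 4-benzyloxybenzyl cation, and a dehydrative intramolecular Friedel-Crafts alkylation, again steered by C3, closes lactone ring A to the O-benzyl lactone F5. H2 and Pd/C as in step 9 lead to 23.

### 2. Step 11

**What may go wrong**
- No hydrogen is taken up, because the tetrasubstituted C3'=C4' bond is flanked by the twisted anisyl ring, the 5'-methoxy group and the C3 branch and cannot lie flat on the metal.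
- Facial selectivity is poor if the rotamer with C3-H beside C2'=O takes part.

**Fallback (sets out from 23, comes back at 24)**

Reduction by electron transfer is used, which does not depend on adsorption. SmI2 in THF-N,N-dimethylacetamide with t-BuOH at rt (the known conjugate reduction of unsaturated esters) should put two electrons into the low-lying aryl-conjugated lactone system. Protonation at C4' should come from the face away from the C4 diarylmethine. Kinetic protonation at C3' should come from the face opposite the C4' aryl group, which is the same face, so the cis product 24 is expected. This fallback makes no compound outside the list.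

### 3. Step 12

**What may go wrong**
- C3' epimerises from cis to trans through Lewis acid-promoted enolisation of lactone B.
- The hindered ring B ethers are cleaved incompletely at the low temperature that this concern imposes.
- Ring B is oxidised by air during aqueous work-up.

**Fallback (sets out from 23, comes back at 25)**

The order of the last two operations is reversed. BBr3 is applied to 23, where C3' and C4' are still sp2 carbons and unit A is in its more stable trans form, so room temperature can be used, and this gives the heptahydroxy coumarin-lactone F6. Hydrogenation of F6 (H2, Pd(OH)2/C, EtOAc-AcOH) then sets C3' and C4' in the final, neutral operation, and 25 is obtained by filtration and evaporation under argon without aqueous work-up.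

## Further compounds

F1 | step 10 | (S)-4-benzyl-3-(CouB-acetyl)oxazolidin-2-one | O=C(CC1=C(c2ccc(OC)cc2)c2c(OC)c(OC)c(OC)c(OC)c2OC1=O)N1[C@@H](Cc2ccccc2)COC1=O
F2 | step 10 | (S)-4-benzyl-3-[(2S,3S)-3-(4-benzyloxyphenyl)-2-CouB-3-hydroxypropanoyl]oxazolidin-2-one | O=C([C@H]([C@H](O)c1ccc(OCc2ccccc2)cc1)C1=C(c2ccc(OC)cc2)c2c(OC)c(OC)c(OC)c(OC)c2OC1=O)N1[C@@H](Cc2ccccc2)COC1=O
F3 | step 10 | (2S,3S)-3-(4-benzyloxyphenyl)-2-CouB-3-hydroxypropanoic acid | OC(=O)[C@H]([C@H](O)c1ccc(OCc2ccccc2)cc1)C1=C(c2ccc(OC)cc2)c2c(OC)c(OC)c(OC)c(OC)c2OC1=O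
F4 | step 10 | 3,5-dimethoxyphenyl (2S,3S)-3-(4-benzyloxyphenyl)-2-CouB-3-hydroxypropanoate | COc1cc(OC)cc(OC(=O)[C@H]([C@H](O)c2ccc(OCc3ccccc3)cc2)C2=C(c3ccc(OC)cc3)c3c(OC)c(OC)c(OC)c(OC)c3OC2=O)c1
F5 | step 10 | (3R,4R)-4-(4-benzyloxyphenyl)-5,7-dimethoxy-3-CouB-chroman-2-one | O=C1Oc2cc(OC)cc(OC)c2[C@@H](c2ccc(OCc3ccccc3)cc2)[C@@H]1C1=C(c2ccc(OC)cc2)c2c(OC)c(OC)c(OC)c(OC)c2OC1=O
F0 | step 11 | none | none
F6 | step 12 | (3R,4R)-5,7-dihydroxy-4-(4-hydroxyphenyl)-3-[5,6,7,8-tetrahydroxy-4-(4-hydroxyphenyl)-2-oxo-2H-chromen-3-yl]chroman-2-one | O=C1Oc2cc(O)cc(O)c2[C@@H](c2ccc(O)cc2)[C@@H]1C1=C(c2ccc(O)cc2)c2c(O)c(O)c(O)c(O)c2OC1=O
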